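**Plan**

- Retrosynthesis: the ring-B side chains are removed first (O4'–prenyl, then C5'–C(CH3)2CH=CH2 by a Claisen shift from O4'). The C3–C4 bond of the chroman is then traced back to a C3–NH–C4 unit in a 3-aryl-tetrahydro-1,4-benzoxazepine. This is opened at N–C4 (reductive amination), O1–C2 (Mitsunobu) and C2–C3 (vinyl addition to a ring-B sulfinimine).
- Enabling feature: C3 (carrying ring B) and C4 (on C4a of ring A) are both benzylic. A nitrogen placed between them is a dibenzylic secondary amine that can leave as N2 while C3 and C4 recombine.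
- Forward order: ring-B aldehyde → sulfinimine → vinyl adduct → N-Boc arylglycinol; ether link to the ring-A salicylaldehyde; the seven-membered oxazepine closes by reductive amination and is contracted to the six-membered chroman by nitrogen deletion; debenzylation, prenylation, Claisen shift, second prenylation and desilylation complete ring B.
- Stereochemistry: the only stereocentre, C3 (R), is set as a C–N centre by auxiliary-controlled vinyl Grignard addition to the (R)-tert-butanesulfinyl imine and is to be carried through the nitrogen deletion with retention.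

Key step: step 9

Assumption: isoflavan numbering is used (O1, C2, C3, C4, ring A C4a–C8a, ring B C1'–C6'); the bulky 2'-O-silyl ether is assumed not to chelate magnesium, so the usual cyclic model governs step 3.

**Route**

Step 1
Reactants: 1 4-(benzyloxy)-2-hydroxybenzaldehyde
Product: 2 4-(benzyloxy)-2-(triisopropylsilyloxy)benzaldehyde
Conditions: TIPSOTf, 2,6-lutidine, CH2Cl2, 0 °C to rt
Reagents that add atoms: triisopropylsilyl trifluoromethanesulfonate, CC(C)[Si](C(C)C)(C(C)C)OS(=O)(=O)C(F)(F)F
Why: O-silylation with the silyl triflate overcomes the hydrogen bond of the ortho-phenol to the formyl group, and the bulky, poorly coordinating TIPS ether is chosen because it should resist the Grignard, acid and hydride steps ahead and leave only with fluoride at the end.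

Step 2
Reactants: 2 4-(benzyloxy)-2-(triisopropylsilyloxy)benzaldehyde
Product: 3 (R)-N-[(E)-[4-(benzyloxy)-2-(triisopropylsilyloxy)phenyl]methylidene]-2-methylpropane-2-sulfinamide
Conditions: (R)-t-BuS(O)NH2, Ti(OEt)4, THF, rt to 50 °C
Reagents that add atoms: (R)-2-methylpropane-2-sulfinamide, CC(C)(C)[S@@](=O)N
Why: Titanium(IV) ethoxide-mediated condensation of an aldehyde with tert-butanesulfinamide (N-sulfinyl imine formation) removes the water as it forms and should give only the E aldimine without touching the silyl ether.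

Step 3
Reactants: 3 (R)-N-[(E)-[4-(benzyloxy)-2-(triisopropylsilyloxy)phenyl]methylidene]-2-methylpropane-2-sulfinamide; 4 vinylmagnesium bromide
Product: 5 (R)-N-[(1S)-1-[4-(benzyloxy)-2-(triisopropylsilyloxy)phenyl]prop-2-en-1-yl]-2-methylpropane-2-sulfinamide
Conditions: CH2=CHMgBr (THF solution), CH2Cl2, −78 to −40 °C; aq. NH4Cl
Reagents that add atoms: vinylmagnesium bromide (4), C=C[Mg]Br
Why: Grignard 1,2-addition to an N-tert-butanesulfinyl aldimine in a non-coordinating solvent runs through the six-membered chair transition state with magnesium on the sulfinyl oxygen, so vinyl should add to the Si face of the (R)-sulfinimine and set the future C3 as the (S)-allylic amine (R once the vinyl carbon carries oxygen), the minor diastereomer being removable by chromatography.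

Step 4
Reactants: 5 (R)-N-[(1S)-1-[4-(benzyloxy)-2-(triisopropylsilyloxy)phenyl]prop-2-en-1-yl]-2-methylpropane-2-sulfinamide
Product: 7 tert-butyl N-[(1S)-1-[4-(benzyloxy)-2-(triisopropylsilyloxy)phenyl]prop-2-en-1-yl]carbamate, via amine hydrochloride 6 (not isolated)
Conditions: HCl (4 M in dioxane), MeOH, 0 °C; evaporate; then Boc2O, Et3N, CH2Cl2, rt
Reagents that add atoms: di-tert-butyl dicarbonate, CC(C)(C)OC(=O)OC(=O)OC(C)(C)C
Why: Acidic methanolysis of the S–N bond followed by carbamate formation (Boc protection) exchanges the ozone-sensitive sulfinyl group for a carbamate without involving the stereocentre, the short cold acid treatment being tolerated by aryl TIPS ethers.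

Step 5
Reactants: 7 tert-butyl N-[(1S)-1-[4-(benzyloxy)-2-(triisopropylsilyloxy)phenyl]prop-2-en-1-yl]carbamate
Product: 9 tert-butyl N-[(1R)-1-[4-(benzyloxy)-2-(triisopropylsilyloxy)phenyl]-2-hydroxyethyl]carbamate, via ozonide 8 (not isolated)
Conditions: O3, CH2Cl2, −78 °C (Sudan Red 7B end point); then MeOH, NaBH4, −78 to 0 °C
Reagents that add atoms: ozone, [O-][O+]=O
Why: Ozonolysis of the only alkene with reductive work-up by borohydride in the same flask gives the primary alcohol, the α-amino aldehyde being reduced as it forms at low temperature so that the arylglycine-type centre should not enolise, while the dye end point protects the electron-rich ring.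

Step 6
Reactants: 10 2,4-dihydroxybenzaldehyde
Product: 11 2-hydroxy-4-(triisopropylsilyloxy)benzaldehyde
Conditions: TIPSCl (1.05 equiv), imidazole, CH2Cl2, 0 °C
Reagents that add atoms: triisopropylsilyl chloride, CC(C)[Si](Cl)(C(C)C)C(C)C
Why: Regioselective O-silylation is expected because the 2-OH is held in a hydrogen bond to the formyl group, leaving the unhindered 4-OH to react with one equivalent of silyl chloride.

Step 7
Reactants: 9 tert-butyl N-[(1R)-1-[4-(benzyloxy)-2-(triisopropylsilyloxy)phenyl]-2-hydroxyethyl]carbamate; 11 2-hydroxy-4-(triisopropylsilyloxy)benzaldehyde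
Product: 12 tert-butyl N-[(1R)-1-[4-(benzyloxy)-2-(triisopropylsilyloxy)phenyl]-2-[2-formyl-5-(triisopropylsilyloxy)phenoxy]ethyl]carbamate
Conditions: PPh3, DIAD, THF, 0 °C to rt
Reagents that add atoms: none
Why: Mitsunobu etherification of a primary alcohol with an acidic salicylaldehyde phenol forms the O1–C2 bond under neutral conditions, the stereocentre not being the reacting carbon and the carbamate N–H being too weak an acid to compete.

Step 8
Reactants: 12 tert-butyl N-[(1R)-1-[4-(benzyloxy)-2-(triisopropylsilyloxy)phenyl]-2-[2-formyl-5-(triisopropylsilyloxy)phenoxy]ethyl]carbamate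
Product: 15 (3R)-3-[4-(benzyloxy)-2-(triisopropylsilyloxy)phenyl]-8-(triisopropylsilyloxy)-2,3,4,5-tetrahydro-1,4-benzoxazepine, via amino aldehyde 13 (not isolated), via cyclic imine 14 (not isolated)
Conditions: TFA, CH2Cl2, 0 °C; evaporate; then Et3N, NaBH(OAc)3, ClCH2CH2Cl, rt
Reagents that add atoms: none
Why: Acidolysis of the Boc group should be faster than ionisation of the electron-rich benzylic C–N bond and leaves an inert ammonium ion, which on neutralisation condenses with the ortho-formyl group to the seven-membered cyclic imine that triacetoxyborohydride reduces (intramolecular reductive amination), a standard entry to tetrahydro-1,4-benzoxazepines.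

Step 9
Reactants: 15 (3R)-3-[4-(benzyloxy)-2-(triisopropylsilyloxy)phenyl]-8-(triisopropylsilyloxy)-2,3,4,5-tetrahydro-1,4-benzoxazepine
Product: 18 (3R)-4'-(benzyloxy)-7,2'-bis(triisopropylsilyloxy)isoflavan, via N-amination adduct 16 (not isolated), via isodiazene 17 (not isolated)
Conditions: N-(benzyloxy)-N-(pivaloyloxy)-4-(trifluoromethyl)benzamide (1.5 equiv), THF (0.2 M), Ar, rt to 45 °C
Reagents that add atoms: none
Why: Proposed new method: the secondary amine attacks the electrophilic amide nitrogen of the N-acyloxy-N-alkoxyamide with loss of pivalate to give 16, which expels benzyl 4-(trifluoromethyl)benzoate by shift of the benzyloxy group to the carbonyl carbon and leaves the 1,1-diazene 17; 17 loses N2 to a singlet 1,6-diradical whose two benzylic ends, C3 on ring B and C4 on ring A, recombine. The closest known reaction type is the nitrogen deletion of dibenzylic secondary amines through isodiazenes, including ring contractions of cyclic amines with retention in pyrrolidine-to-cyclobutane cases, whereas retention at a benzylic centre in a seven-to-six contraction has not been shown. The chroman ring closes by intramolecular radical–radical coupling of the 1,6-diradical (six-membered ring closure forming C3–C4) in place of the C3–N–C4 unit of the oxazepine. No new stereocentre is made; the C3 centre from step 3 has to be carried over with retention, which needs C4 to bond to the face of the C3 radical that nitrogen has just left before the C2–C3 bond rotates. The short O1–C2 tether, the spin-paired state of the diradical and the 2'-OTIPS group, which should raise the barrier to rotation of the planar benzylic C3 radical, are relied on for this, and chemoselectivity is not in question because 15 holds no other N–H or O–H bond; the reaction is started at rt and warmed only if needed, and the enantiomeric purity of 18 is the first thing to measure.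

Step 10
Reactants: 18 (3R)-4'-(benzyloxy)-7,2'-bis(triisopropylsilyloxy)isoflavan
Product: 19 (3R)-4'-hydroxy-7,2'-bis(triisopropylsilyloxy)isoflavan
Conditions: H2 (1 atm), 10% Pd/C, EtOAc, rt
Reagents that add atoms: none
Why: Hydrogenolysis of the benzyl ether over palladium frees only the 4'-OH, since the benzylic C–N bonds that it would have threatened are gone and aryl silyl ethers and the chroman are inert.

Step 11
Reactants: 19 (3R)-4'-hydroxy-7,2'-bis(triisopropylsilyloxy)isoflavan; 20 prenyl bromide
Product: 21 (3R)-4'-(3-methylbut-2-enyloxy)-7,2'-bis(triisopropylsilyloxy)isoflavan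
Conditions: prenyl bromide, K2CO3, acetone, 50 °C
Reagents that add atoms: prenyl bromide (20), CC(C)=CCBr
Why: Williamson O-alkylation of the single free phenol with an allylic bromide and anhydrous carbonate in acetone is mild enough to leave the two aryl TIPS ethers in place.

Step 12
Reactants: 21 (3R)-4'-(3-methylbut-2-enyloxy)-7,2'-bis(triisopropylsilyloxy)isoflavan
Product: 22 (3R)-4'-hydroxy-5'-(2-methylbut-3-en-2-yl)-7,2'-bis(triisopropylsilyloxy)isoflavan
Conditions: PhNEt2, 190 °C, sealed tube, Ar
Reagents that add atoms: none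
Why: The aromatic Claisen rearrangement ([3,3]-sigmatropic shift) transfers the prenyl group with allylic inversion as the 1,1-dimethylallyl group to C5', because C3' is flanked by the OTIPS group and disfavoured by the meta donor while the para position C1' is substituted, and the amine solvent should suppress acid-catalysed cyclisation and abnormal Claisen pathways.

Step 13
Reactants: 22 (3R)-4'-hydroxy-5'-(2-methylbut-3-en-2-yl)-7,2'-bis(triisopropylsilyloxy)isoflavan; 20 prenyl bromide
Product: 23 (3R)-5'-(2-methylbut-3-en-2-yl)-4'-(3-methylbut-2-enyloxy)-7,2'-bis(triisopropylsilyloxy)isoflavan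
Conditions: prenyl bromide, K2CO3, acetone, reflux
Reagents that add atoms: prenyl bromide (20), CC(C)=CCBr
Why: Williamson O-alkylation with the reactive allylic bromide should still proceed at the phenol next to the quaternary carbon, and carbonate in acetone favours O- over C-alkylation.

Step 14
Reactants: 23 (3R)-5'-(2-methylbut-3-en-2-yl)-4'-(3-methylbut-2-enyloxy)-7,2'-bis(triisopropylsilyloxy)isoflavan
Product: 24 Manuifolin D
Conditions: TBAF, AcOH, THF, 0 °C to rt
Reagents that add atoms: none
Why: Fluoride-induced cleavage of both aryl silyl ethers (desilylation), buffered with acetic acid, releases the 7- and 2'-phenols without any acid or hydrogenation step that would endanger the prenyl ether and the terminal alkene.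

**Compound list**

1 | 4-(benzyloxy)-2-hydroxybenzaldehyde | O=Cc1ccc(OCc2ccccc2)cc1O | starting material
2 | 4-(benzyloxy)-2-(triisopropylsilyloxy)benzaldehyde | O=Cc1ccc(OCc2ccccc2)cc1O[Si](C(C)C)(C(C)C)C(C)C | intermediate
3 | (R)-N-[(E)-[4-(benzyloxy)-2-(triisopropylsilyloxy)phenyl]methylidene]-2-methylpropane-2-sulfinamide | CC(C)(C)[S@@](=O)/N=C/c1ccc(OCc2ccccc2)cc1O[Si](C(C)C)(C(C)C)C(C)C | intermediate
4 | vinylmagnesium bromide | C=C[Mg]Br | starting material
5 | (R)-N-[(1S)-1-[4-(benzyloxy)-2-(triisopropylsilyloxy)phenyl]prop-2-en-1-yl]-2-methylpropane-2-sulfinamide | C=C[C@H](N[S@](=O)C(C)(C)C)c1ccc(OCc2ccccc2)cc1O[Si](C(C)C)(C(C)C)C(C)C | intermediate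
6 | (1S)-1-[4-(benzyloxy)-2-(triisopropylsilyloxy)phenyl]prop-2-en-1-aminium chloride | C=C[C@H]([NH3+])c1ccc(OCc2ccccc2)cc1O[Si](C(C)C)(C(C)C)C(C)C.[Cl-] | intermediate
7 | tert-butyl N-[(1S)-1-[4-(benzyloxy)-2-(triisopropylsilyloxy)phenyl]prop-2-en-1-yl]carbamate | C=C[C@H](NC(=O)OC(C)(C)C)c1ccc(OCc2ccccc2)cc1O[Si](C(C)C)(C(C)C)C(C)C | intermediate
8 | tert-butyl N-[(R)-[4-(benzyloxy)-2-(triisopropylsilyloxy)phenyl](1,2,4-trioxolan-3-yl)methyl]carbamate (ozonide, both epimers at the trioxolane carbon) | O1COOC1[C@H](NC(=O)OC(C)(C)C)c2ccc(OCc3ccccc3)cc2O[Si](C(C)C)(C(C)C)C(C)C | intermediate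
9 | tert-butyl N-[(1R)-1-[4-(benzyloxy)-2-(triisopropylsilyloxy)phenyl]-2-hydroxyethyl]carbamate | OC[C@H](NC(=O)OC(C)(C)C)c1ccc(OCc2ccccc2)cc1O[Si](C(C)C)(C(C)C)C(C)C | intermediate
10 | 2,4-dihydroxybenzaldehyde | O=Cc1ccc(O)cc1O | starting material
11 | 2-hydroxy-4-(triisopropylsilyloxy)benzaldehyde | O=Cc1ccc(O[Si](C(C)C)(C(C)C)C(C)C)cc1O | intermediate
12 | tert-butyl N-[(1R)-1-[4-(benzyloxy)-2-(triisopropylsilyloxy)phenyl]-2-[2-formyl-5-(triisopropylsilyloxy)phenoxy]ethyl]carbamate | O=Cc1ccc(O[Si](C(C)C)(C(C)C)C(C)C)cc1OC[C@H](NC(=O)OC(C)(C)C)c1ccc(OCc2ccccc2)cc1O[Si](C(C)C)(C(C)C)C(C)C | intermediate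
13 | 2-[(2R)-2-amino-2-[4-(benzyloxy)-2-(triisopropylsilyloxy)phenyl]ethoxy]-4-(triisopropylsilyloxy)benzaldehyde, trifluoroacetate salt | O=Cc1ccc(O[Si](C(C)C)(C(C)C)C(C)C)cc1OC[C@H]([NH3+])c1ccc(OCc2ccccc2)cc1O[Si](C(C)C)(C(C)C)C(C)C.[O-]C(=O)C(F)(F)F | intermediate
14 | (3R)-3-[4-(benzyloxy)-2-(triisopropylsilyloxy)phenyl]-8-(triisopropylsilyloxy)-2,3-dihydro-1,4-benzoxazepine | c1ccccc1COc1ccc([C@@H]2COc3cc(O[Si](C(C)C)(C(C)C)C(C)C)ccc3C=N2)c(O[Si](C(C)C)(C(C)C)C(C)C)c1 | intermediate
15 | (3R)-3-[4-(benzyloxy)-2-(triisopropylsilyloxy)phenyl]-8-(triisopropylsilyloxy)-2,3,4,5-tetrahydro-1,4-benzoxazepine | c1ccccc1COc1ccc([C@@H]2COc3cc(O[Si](C(C)C)(C(C)C)C(C)C)ccc3CN2)c(O[Si](C(C)C)(C(C)C)C(C)C)c1 | intermediate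
16 | N-(benzyloxy)-N-[(3R)-3-[4-(benzyloxy)-2-(triisopropylsilyloxy)phenyl]-8-(triisopropylsilyloxy)-2,3-dihydro-1,4-benzoxazepin-4(5H)-yl]-4-(trifluoromethyl)benzamide | c1ccccc1COc1ccc([C@@H]2COc3cc(O[Si](C(C)C)(C(C)C)C(C)C)ccc3CN2N(OCc4ccccc4)C(=O)c5ccc(C(F)(F)F)cc5)c(O[Si](C(C)C)(C(C)C)C(C)C)c1 | intermediate
17 | 1,1-diazene (isodiazene) of 15, exocyclic N on the ring nitrogen | c1ccccc1COc1ccc([C@@H]2COc3cc(O[Si](C(C)C)(C(C)C)C(C)C)ccc3C[N+]2=[N-])c(O[Si](C(C)C)(C(C)C)C(C)C)c1 | intermediate
18 | (3R)-4'-(benzyloxy)-7,2'-bis(triisopropylsilyloxy)isoflavan | c1ccccc1COc1ccc([C@@H]2COc3cc(O[Si](C(C)C)(C(C)C)C(C)C)ccc3C2)c(O[Si](C(C)C)(C(C)C)C(C)C)c1 | intermediate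
19 | (3R)-4'-hydroxy-7,2'-bis(triisopropylsilyloxy)isoflavan | Oc1ccc([C@@H]2COc3cc(O[Si](C(C)C)(C(C)C)C(C)C)ccc3C2)c(O[Si](C(C)C)(C(C)C)C(C)C)c1 | intermediate
20 | prenyl bromide (1-bromo-3-methylbut-2-ene) | CC(C)=CCBr | starting material
21 | (3R)-4'-(3-methylbut-2-enyloxy)-7,2'-bis(triisopropylsilyloxy)isoflavan | CC(C)=CCOc1ccc([C@@H]2COc3cc(O[Si](C(C)C)(C(C)C)C(C)C)ccc3C2)c(O[Si](C(C)C)(C(C)C)C(C)C)c1 | intermediate
22 | (3R)-4'-hydroxy-5'-(2-methylbut-3-en-2-yl)-7,2'-bis(triisopropylsilyloxy)isoflavan | C=CC(C)(C)c1cc([C@@H]2COc3cc(O[Si](C(C)C)(C(C)C)C(C)C)ccc3C2)c(O[Si](C(C)C)(C(C)C)C(C)C)cc1O | intermediate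
23 | (3R)-5'-(2-methylbut-3-en-2-yl)-4'-(3-methylbut-2-enyloxy)-7,2'-bis(triisopropylsilyloxy)isoflavan | C=CC(C)(C)c1cc([C@@H]2COc3cc(O[Si](C(C)C)(C(C)C)C(C)C)ccc3C2)c(O[Si](C(C)C)(C(C)C)C(C)C)cc1OCC=C(C)C | intermediate
24 | Manuifolin D, (3R)-7,2'-dihydroxy-5'-(2-methylbut-3-en-2-yl)-4'-(3-methylbut-2-enyloxy)isoflavan | C=CC(C)(C)c1cc([C@@H]2COc3cc(O)ccc3C2)c(O)cc1OCC=C(C)C | target

**Step count and risks**

Total step count: 14. Longest linear sequence: 13 (steps 1–5 and 7–14; step 6 is the side branch).

Steps most likely to fail: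

1. Step 9. The C3 benzylic radical may rotate about C2–C3 before the ring closes, eroding the configuration, or N-amination of the hindered amine next to the 2'-OTIPS aryl group may stall. The fallback forms the isoflavan by C–C chemistry of known type; it sets out from 2 and 11 and comes back at 18. Wittig methoxymethylenation of 2 (MeOCH2PPh3Cl, NaHMDS) would give the enol ether 4-(benzyloxy)-1-(2-methoxyethenyl)-2-(triisopropylsilyloxy)benzene F1. Mild acid hydrolysis would give [4-(benzyloxy)-2-(triisopropylsilyloxy)phenyl]acetaldehyde F2, and Pinnick oxidation would give [4-(benzyloxy)-2-(triisopropylsilyloxy)phenyl]acetic acid F3. Perkin-type condensation of this acid with salicylaldehyde 11 (Ac2O, Et3N, heat) would give 3-[4-(benzyloxy)-2-(triisopropylsilyloxy)phenyl]-7-(triisopropylsilyloxy)-2H-chromen-2-one F4. DIBAL-H reduction of the lactone would give (2Z)-2-[4-(benzyloxy)-2-(triisopropylsilyloxy)phenyl]-3-[2-hydroxy-4-(triisopropylsilyloxy)phenyl]prop-2-en-1-ol F5. Mitsunobu cyclisation would close 3-[4-(benzyloxy)-2-(triisopropylsilyloxy)phenyl]-7-(triisopropylsilyloxy)-2H-chromene F6. Iridium–phosphinooxazoline-catalysed asymmetric hydrogenation of the C3=C4 alkene, a known reaction of 3-aryl-2H-chromenes, would then set C3 and give 18; the catalyst antipode that delivers the R product would have to be found by trial.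

2. Step 12. At the temperature needed, the prenyl group may be lost from oxygen, or the ortho-(1,1-dimethylallyl)phenol may react further (cyclisation onto the alkene, abnormal Claisen shift). The fallback installs the reverse-prenyl group by cross-coupling; it sets out from 19 and comes back at 22. Bromination ortho to the free phenol with NBS at low temperature would give (3R)-5'-bromo-4'-hydroxy-7,2'-bis(triisopropylsilyloxy)isoflavan F7, C5' being the only open activated position of that ring. Suzuki–Miyaura coupling with prenylboronic acid pinacol ester, under ligand control for bond formation at the γ-carbon of the allyl unit, would then give 22.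

3. Step 5. The transient N-Boc α-aryl-α-amino aldehyde may epimerise under the basic borohydride conditions, or ozone may attack the electron-rich ring. The fallback avoids both the aldehyde and ozone; it sets out from 2 and comes back at 9, bypassing steps 2–5. Wittig methylenation of 2 would give 4-(benzyloxy)-1-ethenyl-2-(triisopropylsilyloxy)benzene F8. Sharpless asymmetric aminohydroxylation (tert-butyl carbamate, t-BuOCl, NaOH, K2OsO2(OH)4, (DHQD)2PHAL, n-PrOH/H2O) should place nitrogen at the benzylic carbon on the face that gives the (R)-carbamate 9.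

Further compounds
F1 | step 9 | 4-(benzyloxy)-1-(2-methoxyethenyl)-2-(triisopropylsilyloxy)benzene (E/Z mixture) | COC=Cc1ccc(OCc2ccccc2)cc1O[Si](C(C)C)(C(C)C)C(C)C
F2 | step 9 | [4-(benzyloxy)-2-(triisopropylsilyloxy)phenyl]acetaldehyde | O=CCc1ccc(OCc2ccccc2)cc1O[Si](C(C)C)(C(C)C)C(C)C
F3 | step 9 | [4-(benzyloxy)-2-(triisopropylsilyloxy)phenyl]acetic acid | OC(=O)Cc1ccc(OCc2ccccc2)cc1O[Si](C(C)C)(C(C)C)C(C)C
F4 | step 9 | 3-[4-(benzyloxy)-2-(triisopropylsilyloxy)phenyl]-7-(triisopropylsilyloxy)-2H-chromen-2-one | O=C1Oc2cc(O[Si](C(C)C)(C(C)C)C(C)C)ccc2C=C1c1ccc(OCc2ccccc2)cc1O[Si](C(C)C)(C(C)C)C(C)C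
F5 | step 9 | (2Z)-2-[4-(benzyloxy)-2-(triisopropylsilyloxy)phenyl]-3-[2-hydroxy-4-(triisopropylsilyloxy)phenyl]prop-2-en-1-ol | OC/C(=C\c1ccc(O[Si](C(C)C)(C(C)C)C(C)C)cc1O)c1ccc(OCc2ccccc2)cc1O[Si](C(C)C)(C(C)C)C(C)C
F6 | step 9 | 3-[4-(benzyloxy)-2-(triisopropylsilyloxy)phenyl]-7-(triisopropylsilyloxy)-2H-chromene | c1ccccc1COc1ccc(C2=Cc3ccc(O[Si](C(C)C)(C(C)C)C(C)C)cc3OC2)c(O[Si](C(C)C)(C(C)C)C(C)C)c1
F7 | step 12 | (3R)-5'-bromo-4'-hydroxy-7,2'-bis(triisopropylsilyloxy)isoflavan | Brc1cc([C@@H]2COc3cc(O[Si](C(C)C)(C(C)C)C(C)C)ccc3C2)c(O[Si](C(C)C)(C(C)C)C(C)C)cc1O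
F8 | step 5 | 4-(benzyloxy)-1-ethenyl-2-(triisopropylsilyloxy)benzene | C=Cc1ccc(OCc2ccccc2)cc1O[Si](C(C)C)(C(C)C)C(C)C
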